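**Retrosynthetic overview**

1. Numbering used throughout: ring A = C1–C5 and C10 (C4 carries the gem-dimethyl group), ring B = C5–C10, side chain C11–C15 on C9. Ring B is a cyclohexene whose only C=C is the ring-fusion bond C5=C10, directly opposite the C7–C8 bond, and C6 carries oxygen. This is the retron of a Diels–Alder reaction between a 1-oxygenated diene C6=C5–C10=C9, exocyclic on ring A and held s-cis by it, and an (E)-crotonyl dienophile C7=C8.
2. The C7 acetate comes from a C7 acetyl group (enzymatic Baeyer–Villiger oxidation, retention), and that from a C7 acyl oxazolidinone; C6–C7 and C8–C9 are formed together in the auxiliary-controlled endo cycloaddition (ring B, four stereocentres).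
3. The (E)-silyl dienol ether comes from a β,γ-unsaturated aldehyde, that from a spiro-epoxide, that from an enone; C6 is added without ever breaking the C10=C9 geometry.
4. Ring A and the (Z)-tetrasubstituted C10=C9 alkene come from one nickel-catalysed alkylative ynal cyclization (C5–C10 and C9–C11 formed cis); the C11–C15 zinc reagent carries C13 from (S)-linalool.
5. Ring order: ring A (step 7), then ring B (step 12).

Key step: step 12

Assumption: (S)-(+)-linalool of high enantiomeric purity is taken as the commercial source of C13; this centre is never touched in the route.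

**Route**

Step 1
Reactants: 1 (S)-(+)-linalool
Product: 3 (5S)-5-ethenyl-5-methyloxolan-2-ol (anomer mixture), via secondary ozonide 2 (not isolated)
Conditions: O3 (1 equiv, indicator end point), CH2Cl2, −78 °C; then Me2S, −78 °C to rt
Reagents that add atoms: ozone ([O-][O+]=O)
Why: Criegee ozonolysis with reductive work-up cleaves the electron-rich trisubstituted alkene much faster than the vinyl group, and the γ-hydroxy aldehyde closes to the lactol without touching the stereocentre.

Step 2
Reactants: 3 (5S)-5-ethenyl-5-methyloxolan-2-ol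
Product: 4 (5S)-5-ethenyl-5-methyloxolan-2-one
Conditions: TEMPO (10 mol%), PhI(OAc)2, CH2Cl2, rt
Reagents that add atoms: none
Why: Oxoammonium oxidation of a lactol to the lactone is mild and should leave the vinyl group and the tertiary centre alone.

Step 3
Reactants: 4 (5S)-5-ethenyl-5-methyloxolan-2-one
Product: 7 (4S)-4-methyl-4-[(triethylsilyl)oxy]hex-5-enoic acid, via lithium hydroxy carboxylate 5 (not isolated), via bis-silylated ester 6 (not isolated)
Conditions: LiOH, THF/H2O, rt, evaporate; Et3SiOTf, 2,6-lutidine, CH2Cl2, 0 °C; then MeOH/H2O, K2CO3 (cat.), 0 °C, work-up at pH 5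
Reagents that add atoms: lithium hydroxide ([Li+].[OH-]); triethylsilyl trifluoromethanesulfonate (CC[Si](CC)(CC)OS(=O)(=O)C(F)(F)F)
Why: Saponification opens the lactone, silylation caps the tertiary alkoxide and the carboxylate, and only the labile silyl ester is cleaved again, so the tertiary silyl ether blocks relactonization.

Step 4
Reactants: 7 (4S)-4-methyl-4-[(triethylsilyl)oxy]hex-5-enoic acid
Product: 9 triethyl{[(3S)-5-iodo-3-methylpent-1-en-3-yl]oxy}silane, via thiohydroxamate ester 8 (not isolated)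
Conditions: N-hydroxypyridine-2(1H)-thione, DCC, DMAP (cat.), CH2Cl2, 0 °C to rt, dark; then CHI3, hν (tungsten lamp), rt
Reagents that add atoms: iodoform (IC(I)I)
Why: Barton decarboxylative iodination proceeds by a neutral radical chain (primary radical, iodine transfer from CHI3) that should tolerate the vinyl group and the silyl ether and does not involve the stereocentre.

Step 5
Reactants: 10 isobutyronitrile; 11 6-chlorohex-2-yne
Product: 13 2,2-dimethyloct-6-ynenitrile, via lithiated nitrile 12 (not isolated)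
Conditions: LiN(i-Pr)2, THF, −78 °C; then 11, NaI (10 mol%), DMPU, −78 °C to rt
Reagents that add atoms: none
Why: Alkylation of the small α-lithio nitrile with a primary halide (Finkelstein activation) builds the quaternary carbon C4.

Step 6
Reactants: 13 2,2-dimethyloct-6-ynenitrile
Product: 14 2,2-dimethyloct-6-ynal
Conditions: i-Bu2AlH, CH2Cl2, −78 °C; then 1 M HCl, 0 °C
Reagents that add atoms: water (O)
Why: Hydride reduction of the nitrile stops at the aluminium aldimine, which hydrolyses to an aldehyde that has no α-hydrogen and so cannot enolize.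

Step 7
Reactants: 9 triethyl{[(3S)-5-iodo-3-methylpent-1-en-3-yl]oxy}silane; 14 2,2-dimethyloct-6-ynal
Product: 17 (6Z)-2,2-dimethyl-6-{(5S)-5-methyl-5-[(triethylsilyl)oxy]hept-6-en-2-ylidene}cyclohexan-1-ol (both carbinol epimers), via alkyllithium 15 (not isolated), via alkylzinc chloride 16 (not isolated)
Conditions: 9 (1.5 equiv), t-BuLi (3.0 equiv), Et2O, −78 °C; ZnCl2, THF, −78 to 0 °C; then 14, Ni(COD)2 (10 mol%), THF, 0 °C; aq. NH4Cl
Reagents that add atoms: none
Why: In the nickel-catalysed alkylative ynal cyclization, aldehyde and alkyne couple at zerovalent nickel to an oxanickelacyclopentene, and alkyl transfer from zinc with reductive elimination places the C11 chain cis to the new C5–C10 bond, so ring A closes and the alkene geometry (C11 cis to C5, methyl cis to C1) follows from the mechanism; phosphine-free conditions favour alkyl transfer over β-hydride elimination.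

Step 8
Reactants: 17 (6Z)-2,2-dimethyl-6-{(5S)-5-methyl-5-[(triethylsilyl)oxy]hept-6-en-2-ylidene}cyclohexan-1-ol
Product: 18 (6Z)-2,2-dimethyl-6-{(5S)-5-methyl-5-[(triethylsilyl)oxy]hept-6-en-2-ylidene}cyclohexan-1-one
Conditions: Dess–Martin periodinane, NaHCO3, CH2Cl2, 0 °C to rt
Reagents that add atoms: none
Why: Dess–Martin oxidation under buffered conditions merges both carbinol epimers into one enone without isomerizing the tetrasubstituted alkene.

Step 9
Reactants: 18 (6Z)-2,2-dimethyl-6-{(5S)-5-methyl-5-[(triethylsilyl)oxy]hept-6-en-2-ylidene}cyclohexan-1-one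
Product: 19 (8Z)-4,4-dimethyl-8-{(5S)-5-methyl-5-[(triethylsilyl)oxy]hept-6-en-2-ylidene}-1-oxaspiro[2.5]octane (both spiro epimers)
Conditions: Me3S+ I−, KN(SiMe3)2, THF, 0 °C; then 18, 0 °C to rt
Reagents that add atoms: trimethylsulfonium iodide (C[S+](C)C.[I-])
Why: In the Corey–Chaykovsky reaction the small sulfonium methylide adds 1,2 to the hindered enone carbonyl and closes the spiro-epoxide, which brings in C6; the configuration at C5 is lost again later.

Step 10
Reactants: 19 (8Z)-4,4-dimethyl-8-{(5S)-5-methyl-5-[(triethylsilyl)oxy]hept-6-en-2-ylidene}-1-oxaspiro[2.5]octane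
Product: 21 triethyl{[(E)-{(6Z)-2,2-dimethyl-6-{(5S)-5-methyl-5-[(triethylsilyl)oxy]hept-6-en-2-ylidene}cyclohexylidene}methyl]oxy}silane, via β,γ-unsaturated aldehyde 20 (not isolated)
Conditions: MeAl(OC6H2-4-Br-2,6-t-Bu2)2 (20 mol%), CH2Cl2, −78 °C; then Et3N, Et3SiOTf, −78 to −40 °C
Reagents that add atoms: triethylsilyl trifluoromethanesulfonate (CC[Si](CC)(CC)OS(=O)(=O)C(F)(F)F)
Why: Meinwald rearrangement (ionization at the allylic C5, 1,2-hydride shift from C6) gives the β,γ-unsaturated aldehyde, and soft enolization removes its doubly activated C5–H, so the C10=C9 geometry from step 7 is kept; the silyloxy group should end trans to C10 (E) because the cis position is blocked by the inward C11 methylene.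

Step 11
Reactants: 22 (4S)-4-benzyl-1,3-oxazolidin-2-one; 23 (2E)-but-2-enoyl chloride
Product: 25 (4S)-4-benzyl-3-[(2E)-but-2-enoyl]-1,3-oxazolidin-2-one, via lithium oxazolidinide 24 (not isolated)
Conditions: n-BuLi, THF, −78 °C; then 23, −78 to 0 °C
Reagents that add atoms: none
Why: N-acylation of the lithiated oxazolidinone with the acid chloride is a standard way to the crotonyl imide and keeps the (E)-alkene.

Step 12
Reactants: 21 triethyl{[(E)-{(6Z)-2,2-dimethyl-6-{(5S)-5-methyl-5-[(triethylsilyl)oxy]hept-6-en-2-ylidene}cyclohexylidene}methyl]oxy}silane; 25 (4S)-4-benzyl-3-[(2E)-but-2-enoyl]-1,3-oxazolidin-2-one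
Product: 26 (4S)-4-benzyl-3-{[(1R,2R,3R,4R)-3,4,8,8-tetramethyl-4-{(3S)-3-methyl-3-[(triethylsilyl)oxy]pent-4-en-1-yl}-1-[(triethylsilyl)oxy]-1,2,3,4,5,6,7,8-octahydronaphthalen-2-yl]carbonyl}-1,3-oxazolidin-2-one
Conditions: 25 (1.5 equiv), Et2AlCl (2.0 equiv), CH2Cl2, −78 °C; then 21, −78 to −30 °C; aq. NaHCO3/potassium sodium tartrate
Reagents that add atoms: none
Why: The aluminium-chelated s-cis crotonyl imide and the electron-rich 1-silyloxydiene C6=C5–C10=C9 should combine in a Lewis-acid-promoted normal-demand Diels–Alder reaction, concerted but asynchronous with the C8–C9 bond leading, and the closest known reaction type is the Et2AlCl-promoted cycloaddition of N-crotonyl oxazolidinones with 1-oxygenated and alkyl-substituted dienes. Ring B closes as a cyclohexene by suprafacial [4+2] addition across the diene termini C6 and C9, which leaves the new C5=C10 double bond in the ring fusion. The C6 silyloxy donor makes C9 the nucleophilic terminus and pairs it with the β-carbon C8, while C6 bonds to the acyl-bearing C7. C6 and C9 follow from the diene geometry set in steps 7 and 10 (silyloxy and C9 methyl outside, C11 inside, so C6–O and the C9 methyl end cis and C11 trans to both), C7/C8 trans follows from the (E)-alkene, and C6–O/C7-acyl cis follows from the endo transition state with the chelated acyl group under the diene. The absolute configuration comes from the auxiliary, whose benzyl group covers the Re face at C7 of the chelate so that the diene adds to the C7 Si/C8 Re face. The step needs an s-cis diene, which the 1,2-bis(alkylidene)cyclohexane frame of ring A enforces, and it needs the (E)-enol ether, the only isomer that can reach a reactive conformation because the inside position is already taken by C11.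

Step 13
Reactants: 26 (4S)-4-benzyl-3-{[(1R,2R,3R,4R)-3,4,8,8-tetramethyl-4-{(3S)-3-methyl-3-[(triethylsilyl)oxy]pent-4-en-1-yl}-1-[(triethylsilyl)oxy]-1,2,3,4,5,6,7,8-octahydronaphthalen-2-yl]carbonyl}-1,3-oxazolidin-2-one
Product: 28 (1R,2R,3R,4R)-3,4,8,8-tetramethyl-4-{(3S)-3-methyl-3-[(triethylsilyl)oxy]pent-4-en-1-yl}-1-[(triethylsilyl)oxy]-1,2,3,4,5,6,7,8-octahydronaphthalene-2-carboxylic acid, via peroxy acid 27 (not isolated)
Conditions: LiOH, H2O2, THF/H2O (3:1), 0 °C; then Na2SO3; 1 M HCl to pH 4, 0 °C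
Reagents that add atoms: hydrogen peroxide (OO)
Why: Lithium hydroperoxide attacks the exocyclic imide carbonyl selectively and releases the auxiliary without epimerizing C7, and basic peroxide does not touch the unactivated alkenes.

Step 14
Reactants: 28 (1R,2R,3R,4R)-3,4,8,8-tetramethyl-4-{(3S)-3-methyl-3-[(triethylsilyl)oxy]pent-4-en-1-yl}-1-[(triethylsilyl)oxy]-1,2,3,4,5,6,7,8-octahydronaphthalene-2-carboxylic acid
Product: 29 1-[(1R,2R,3R,4R)-3,4,8,8-tetramethyl-4-{(3S)-3-methyl-3-[(triethylsilyl)oxy]pent-4-en-1-yl}-1-[(triethylsilyl)oxy]-1,2,3,4,5,6,7,8-octahydronaphthalen-2-yl]ethan-1-one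
Conditions: MeLi (3 equiv), Et2O, 0 °C to rt; inverse quench into aq. NH4Cl
Reagents that add atoms: methyllithium (C[Li])
Why: Methyllithium adds to the lithium carboxylate to give a stable gem-diolate that collapses to the methyl ketone only on work-up, so over-addition is avoided and C7 keeps its configuration.

Step 15
Reactants: 29 1-[(1R,2R,3R,4R)-3,4,8,8-tetramethyl-4-{(3S)-3-methyl-3-[(triethylsilyl)oxy]pent-4-en-1-yl}-1-[(triethylsilyl)oxy]-1,2,3,4,5,6,7,8-octahydronaphthalen-2-yl]ethan-1-one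
Product: 30 1-[(1R,2R,3R,4R)-1-hydroxy-4-[(3S)-3-hydroxy-3-methylpent-4-en-1-yl]-3,4,8,8-tetramethyl-1,2,3,4,5,6,7,8-octahydronaphthalen-2-yl]ethan-1-one
Conditions: HF·pyridine, pyridine, THF, 0 °C to rt
Reagents that add atoms: none
Why: Buffered fluoride removes both triethylsilyl ethers under conditions mild enough for the β-hydroxy ketone and the tertiary allylic alcohol.

Step 16
Reactants: 30 1-[(1R,2R,3R,4R)-1-hydroxy-4-[(3S)-3-hydroxy-3-methylpent-4-en-1-yl]-3,4,8,8-tetramethyl-1,2,3,4,5,6,7,8-octahydronaphthalen-2-yl]ethan-1-one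
Product: 31 (1S,2R,3S,4R)-1-hydroxy-4-[(3S)-3-hydroxy-3-methylpent-4-en-1-yl]-3,4,8,8-tetramethyl-1,2,3,4,5,6,7,8-octahydronaphthalen-2-yl acetate
Conditions: purified flavin-dependent Baeyer–Villiger monooxygenase (steroid-monooxygenase type), NADP+ (cat.), phosphite dehydrogenase, Na2HPO3, air, Tris–HCl buffer pH 8.0, 10% DMSO, 25 °C
Reagents that add atoms: dioxygen (O=O)
Why: In the enzymatic Baeyer–Villiger oxidation the nucleophilic flavin peroxide adds to the ketone and the more substituted C7 migrates with retention to give the acetate; this class of enzyme converts ring-bound acetyl groups of steroids into acetates and does not epoxidize C=C bonds, which a peracid would attack first.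

**Compound list**

1 | (S)-(+)-linalool, (3S)-3,7-dimethylocta-1,6-dien-3-ol | C=C[C@@](C)(O)CCC=C(C)C | starting material
2 | (3S)-5-(5,5-dimethyl-1,2,4-trioxolan-3-yl)-3-methylpent-1-en-3-ol (secondary ozonide) | C=C[C@@](C)(O)CCC1OOC(C)(C)O1 | intermediate
3 | (5S)-5-ethenyl-5-methyloxolan-2-ol (anomer mixture) | C=C[C@]1(C)CCC(O)O1 | intermediate
4 | (5S)-5-ethenyl-5-methyloxolan-2-one | C=C[C@]1(C)CCC(=O)O1 | intermediate
5 | lithium (4S)-4-hydroxy-4-methylhex-5-enoate | [Li+].[O-]C(=O)CC[C@](C)(O)C=C | intermediate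
6 | triethylsilyl (4S)-4-methyl-4-[(triethylsilyl)oxy]hex-5-enoate | CC[Si](CC)(CC)OC(=O)CC[C@](C)(O[Si](CC)(CC)CC)C=C | intermediate
7 | (4S)-4-methyl-4-[(triethylsilyl)oxy]hex-5-enoic acid | OC(=O)CC[C@](C)(O[Si](CC)(CC)CC)C=C | intermediate
8 | 2-thioxopyridin-1(2H)-yl (4S)-4-methyl-4-[(triethylsilyl)oxy]hex-5-enoate | S=c1ccccn1OC(=O)CC[C@](C)(O[Si](CC)(CC)CC)C=C | intermediate
9 | triethyl{[(3S)-5-iodo-3-methylpent-1-en-3-yl]oxy}silane | C=C[C@@](C)(O[Si](CC)(CC)CC)CCI | intermediate
10 | isobutyronitrile | CC(C)C#N | starting material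
11 | 6-chlorohex-2-yne | CC#CCCCCl | starting material
12 | 2-lithio-2-methylpropanenitrile | CC(C)([Li])C#N | intermediate
13 | 2,2-dimethyloct-6-ynenitrile | CC#CCCCC(C)(C)C#N | intermediate
14 | 2,2-dimethyloct-6-ynal | CC#CCCCC(C)(C)C=O | intermediate
15 | {(3S)-3-methyl-3-[(triethylsilyl)oxy]pent-4-en-1-yl}lithium | C=C[C@@](C)(O[Si](CC)(CC)CC)CC[Li] | intermediate
16 | chloro{(3S)-3-methyl-3-[(triethylsilyl)oxy]pent-4-en-1-yl}zinc | C=C[C@@](C)(O[Si](CC)(CC)CC)CC[Zn]Cl | intermediate
17 | (6Z)-2,2-dimethyl-6-{(5S)-5-methyl-5-[(triethylsilyl)oxy]hept-6-en-2-ylidene}cyclohexan-1-ol (both carbinol epimers) | OC1/C(CCCC1(C)C)=C(/C)CC[C@](C)(O[Si](CC)(CC)CC)C=C | intermediate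
18 | (6Z)-2,2-dimethyl-6-{(5S)-5-methyl-5-[(triethylsilyl)oxy]hept-6-en-2-ylidene}cyclohexan-1-one | O=C1/C(CCCC1(C)C)=C(/C)CC[C@](C)(O[Si](CC)(CC)CC)C=C | intermediate
19 | (8Z)-4,4-dimethyl-8-{(5S)-5-methyl-5-[(triethylsilyl)oxy]hept-6-en-2-ylidene}-1-oxaspiro[2.5]octane (both spiro epimers) | C1OC12/C(CCCC2(C)C)=C(/C)CC[C@](C)(O[Si](CC)(CC)CC)C=C | intermediate
20 | (6Z)-2,2-dimethyl-6-{(5S)-5-methyl-5-[(triethylsilyl)oxy]hept-6-en-2-ylidene}cyclohexane-1-carbaldehyde (both C1 epimers) | O=CC1/C(CCCC1(C)C)=C(/C)CC[C@](C)(O[Si](CC)(CC)CC)C=C | intermediate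
21 | triethyl{[(E)-{(6Z)-2,2-dimethyl-6-{(5S)-5-methyl-5-[(triethylsilyl)oxy]hept-6-en-2-ylidene}cyclohexylidene}methyl]oxy}silane | CC[Si](CC)(CC)O/C=C1/C(CCCC1(C)C)=C(/C)CC[C@](C)(O[Si](CC)(CC)CC)C=C | intermediate
22 | (4S)-4-benzyl-1,3-oxazolidin-2-one | O=C1N[C@@H](Cc2ccccc2)CO1 | starting material
23 | (2E)-but-2-enoyl chloride | C/C=C/C(Cl)=O | starting material
24 | (4S)-4-benzyl-3-lithio-1,3-oxazolidin-2-one | [Li]N1[C@@H](Cc2ccccc2)COC1=O | intermediate
25 | (4S)-4-benzyl-3-[(2E)-but-2-enoyl]-1,3-oxazolidin-2-one | C/C=C/C(=O)N1[C@@H](Cc2ccccc2)COC1=O | intermediate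
26 | (4S)-4-benzyl-3-{[(1R,2R,3R,4R)-3,4,8,8-tetramethyl-4-{(3S)-3-methyl-3-[(triethylsilyl)oxy]pent-4-en-1-yl}-1-[(triethylsilyl)oxy]-1,2,3,4,5,6,7,8-octahydronaphthalen-2-yl]carbonyl}-1,3-oxazolidin-2-one | C=C[C@@](C)(O[Si](CC)(CC)CC)CC[C@@]1(C)C2=C([C@H](O[Si](CC)(CC)CC)[C@H](C(=O)N3[C@@H](Cc4ccccc4)COC3=O)[C@H]1C)C(C)(C)CCC2 | intermediate
27 | (1R,2R,3R,4R)-3,4,8,8-tetramethyl-4-{(3S)-3-methyl-3-[(triethylsilyl)oxy]pent-4-en-1-yl}-1-[(triethylsilyl)oxy]-1,2,3,4,5,6,7,8-octahydronaphthalene-2-carboperoxoic acid | C=C[C@@](C)(O[Si](CC)(CC)CC)CC[C@@]1(C)C2=C([C@H](O[Si](CC)(CC)CC)[C@H](C(=O)OO)[C@H]1C)C(C)(C)CCC2 | intermediate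
28 | (1R,2R,3R,4R)-3,4,8,8-tetramethyl-4-{(3S)-3-methyl-3-[(triethylsilyl)oxy]pent-4-en-1-yl}-1-[(triethylsilyl)oxy]-1,2,3,4,5,6,7,8-octahydronaphthalene-2-carboxylic acid | C=C[C@@](C)(O[Si](CC)(CC)CC)CC[C@@]1(C)C2=C([C@H](O[Si](CC)(CC)CC)[C@H](C(=O)O)[C@H]1C)C(C)(C)CCC2 | intermediate
29 | 1-[(1R,2R,3R,4R)-3,4,8,8-tetramethyl-4-{(3S)-3-methyl-3-[(triethylsilyl)oxy]pent-4-en-1-yl}-1-[(triethylsilyl)oxy]-1,2,3,4,5,6,7,8-octahydronaphthalen-2-yl]ethan-1-one | C=C[C@@](C)(O[Si](CC)(CC)CC)CC[C@@]1(C)C2=C([C@H](O[Si](CC)(CC)CC)[C@H](C(C)=O)[C@H]1C)C(C)(C)CCC2 | intermediate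
30 | 1-[(1R,2R,3R,4R)-1-hydroxy-4-[(3S)-3-hydroxy-3-methylpent-4-en-1-yl]-3,4,8,8-tetramethyl-1,2,3,4,5,6,7,8-octahydronaphthalen-2-yl]ethan-1-one | C=C[C@@](C)(O)CC[C@@]1(C)C2=C([C@H](O)[C@H](C(C)=O)[C@H]1C)C(C)(C)CCC2 | intermediate
31 | (1S,2R,3S,4R)-1-hydroxy-4-[(3S)-3-hydroxy-3-methylpent-4-en-1-yl]-3,4,8,8-tetramethyl-1,2,3,4,5,6,7,8-octahydronaphthalen-2-yl acetate | C=C[C@@](C)(O)CC[C@@]1(C)C2=C([C@H](O)[C@H](OC(C)=O)[C@H]1C)C(C)(C)CCC2 | target

**Step count and risks**

Total step count: 16. Longest linear sequence: 13 steps (steps 1–4, 7–10 and 12–16, from linalool).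

Steps most likely to fail:

Step 12. Bond formation at the fully substituted diene terminus, which carries an inward substituent, may be slow. The stoichiometric aluminium Lewis acid could then protodesilylate the dienol ether, or the reaction could drift into a stepwise Michael pathway with loss of endo and facial control. The fallback sets out from 21 and moves the stereocontrol from the auxiliary to a mild two-point-binding catalyst. Diene 21 and commercial achiral 3-[(2E)-but-2-enoyl]-1,3-oxazolidin-2-one are combined under [Cu(t-Bu-box)](SbF6)2 (10 mol%, CH2Cl2, −20 °C to rt), using the bis(oxazoline) enantiomer that directs the diene to the Si face at C7. This catalyst class is known for crotonyl imides with 1-oxygenated dienes and is tolerant of silyl enol ethers. It should give 3-{[(1R,2R,3R,4R)-3,4,8,8-tetramethyl-4-{(3S)-3-methyl-3-[(triethylsilyl)oxy]pent-4-en-1-yl}-1-[(triethylsilyl)oxy]-1,2,3,4,5,6,7,8-octahydronaphthalen-2-yl]carbonyl}-1,3-oxazolidin-2-one F1, which is cleaved with LiOH/H2O2 as in step 13; the route is rejoined at 28.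

Step 16. The bulky bicyclic ketone may bind poorly in the enzyme's active site, giving low conversion, and acyl migration could occur during a long incubation. The fallback sets out from 29 and does the oxidation chemically on the silyl-protected ketone with a peroxide system that spares C=C bonds: (Me3SiO)2, SnCl4, trans-cyclohexane-1,2-diamine, 4 Å molecular sieves, CH2Cl2, rt. This should give (1S,2R,3S,4R)-3,4,8,8-tetramethyl-4-{(3S)-3-methyl-3-[(triethylsilyl)oxy]pent-4-en-1-yl}-1-[(triethylsilyl)oxy]-1,2,3,4,5,6,7,8-octahydronaphthalen-2-yl acetate F2. Removal of both silyl ethers with HF·pyridine/pyridine (THF, 0 °C) returns to 31.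

Step 10. The allylic cation of the epoxide opening may live long enough to erode the C10=C9 geometry, the aldehyde may slip into conjugation, or the enol ether may form with the wrong geometry. The fallback sets out from 18 and brings in C6 without a cation, by Van Leusen reductive cyanation (p-toluenesulfonylmethyl isocyanide, t-BuOK, DME/t-BuOH, then MeOH). This should give (6Z)-2,2-dimethyl-6-{(5S)-5-methyl-5-[(triethylsilyl)oxy]hept-6-en-2-ylidene}cyclohexane-1-carbonitrile F3. Reduction with i-Bu2AlH (CH2Cl2, −78 °C, buffered hydrolysis) gives aldehyde 20, which is silylated at once with Et3SiOTf/Et3N; the route is rejoined at 21.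

**Further compounds**

F1 | step 12 | 3-{[(1R,2R,3R,4R)-3,4,8,8-tetramethyl-4-{(3S)-3-methyl-3-[(triethylsilyl)oxy]pent-4-en-1-yl}-1-[(triethylsilyl)oxy]-1,2,3,4,5,6,7,8-octahydronaphthalen-2-yl]carbonyl}-1,3-oxazolidin-2-one | C=C[C@@](C)(O[Si](CC)(CC)CC)CC[C@@]1(C)C2=C([C@H](O[Si](CC)(CC)CC)[C@H](C(=O)N3CCOC3=O)[C@H]1C)C(C)(C)CCC2
F2 | step 16 | (1S,2R,3S,4R)-3,4,8,8-tetramethyl-4-{(3S)-3-methyl-3-[(triethylsilyl)oxy]pent-4-en-1-yl}-1-[(triethylsilyl)oxy]-1,2,3,4,5,6,7,8-octahydronaphthalen-2-yl acetate | C=C[C@@](C)(O[Si](CC)(CC)CC)CC[C@@]1(C)C2=C([C@H](O[Si](CC)(CC)CC)[C@H](OC(C)=O)[C@H]1C)C(C)(C)CCC2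
F3 | step 10 | (6Z)-2,2-dimethyl-6-{(5S)-5-methyl-5-[(triethylsilyl)oxy]hept-6-en-2-ylidene}cyclohexane-1-carbonitrile | N#CC1/C(CCCC1(C)C)=C(/C)CC[C@](C)(O[Si](CC)(CC)CC)C=C
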